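(The data are calculated on assumed constants, and the scatter is random.)

Early times in the theta flask show X falling fast, but a plan needs the place where it stops, so follow one molecule of X and ask where it stands at rest.

| setting | theta | delta | flask |
|---|---|---|---|
| X | 1 M | 1 M | 1.0 M |
| D | 1 mol% | 2 mol% | 1 mol% |
| Q | 1.3 mM | 1.3 mM | 1.3 mM |
| temperature | 5 °C | 0 °C | 5 °C |
| remark | the very flask that is asked about, followed so far | run made earlier |  |
| time |  |  | 50 h |

| run | time / h | L / % | X / % |
|---|---|---|---|
| theta | 4.00 | 25.8 | 70.9 |
| theta | 10.0 | 36.9 | 56.1 |
| theta | 20.0 | 39.0 | 50.4 |
| theta | 30.0 | 40.2 | 48.8 |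
| theta | 40.0 | 40.4 | 49.1 |
| delta | 4.00 | 17.6 | 81.4 |
| delta | 8.00 | 27.2 | 68.0 |
| delta | 12.0 | 33.8 | 58.5 |
| delta | 15.0 | 38.3 | 52.8 |
| delta | 20.0 | 43.5 | 46.7 |

(scatter of a reading: 0.5 percentage points)

- east: at 50 h take out 90% of the L then present, then wait 2.0 d
- north: change nothing and wait 2.0 d more
- south-west: at 50 h add D, 100% of the amount charged, then wait 2.0 d
- west: at 50 h raise the temperature by 10 K, then wait 2.0 d

- L taken out counts as made
- additions bring no volume worth counting

- L, in percent of the X first charged, at 50 h
- what to do for the largest gain in L; "none" if nothing gains more than 2 percentage points (east / north / south-west / west / none)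
- L present, with what was taken out counted in, in percent of the X first charged, after north
- L present, with what was taken out counted in, in percent of the X first charged, after south-west

At the last theta reading, at 40.0 h, L stands at 40.4% and X at 49.1%, which leaves 10.5% of the charge unaccounted for; call that share J. L moved by 0.2 percentage points over the last interval, less than the scatter of 0.5 points, so I read the theta flask as at rest. I take that rest as a balance, which means thermodynamic rather than kinetic control. At the fork between X and L the odds are r = L/X = 0.823, an equilibrium constant as read. At the fork between L and J the odds are s = J/L = 0.260. Together they give c = 1/(1 + 1/r + s) = 40.4%, the chance, as read at 5 °C in the theta flask, that a charged molecule stands as L at rest.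

So I commit to c for L at 50 h, and to c again after north. D is the catalyst, and I take r and s to stay as they are when more of it goes in, so south-west also gives c. Delta, colder and with more D, already reads L/X = 0.931, more than r, and since I hold D to leave r as it is, I expect warming to cost L. East removes L, and the pool left behind refills towards the chance c, so I choose east.

The weak link is the word balance, since dead D could also stop a flask. Early loss of X tests it: theta reads 0.0860 /h over 4.00 h, delta 0.0514 /h, less than theta with twice the D. If this rate followed the D charged, going from 5 °C to 0 °C would have to cost a factor of 3.34, which I find too steep, so I keep the balance.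

The forecast says 40.5%, south-west, 40.6% after north and 59% after south-west, holding that “the stall looks like catalyst death rather than equilibrium”.

The flask gives 40.0% at 50 h, with 40.0% after north and 40.0% after south-west, and the best option is east, gaining 22 points. X and L relax with a half-life of 0.114 d by their step, counting both ways, short against 50 h.

    X ⇌ L (K = 0.820, k = 0.00190 /min, Ea = 90.0 kJ/mol, ΔH = −75.0 kJ/mol)
    L + D ⇌ J + D, rate k2*[D]*[L] forward; the back reaction follows from the equilibrium constant (K = 0.280, k = 0.210 /M/min, Ea = 50.0 kJ/mol, ΔH = 13.0 kJ/mol)
    2 D ⇌ Z (K = 160 /M, k = 0.130 /M/min, Ea = 56.0 kJ/mol, ΔH = −63.0 kJ/mol)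
    D + Q → E (k = 14.0 /M/min, Ea = 50.0 kJ/mol)
    (constants at 5 °C)

For east in the flask, if what remains returns to rest and L taken out is counted in, the share x taken out is worth x·c·(1 − c), which is 22 points.

For the neighbour kept at 30 °C, the enthalpies move r to 0.0567 and s to 0.413, so c becomes 5.25%. The computed L there is 5.23%.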